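**Strategy.** The gem-dimethyl dihydropyran ring is disconnected across its two bonds to the shared ring-fusion carbons: the quinolone C3–CH(O) bond and the CMe2–CH bond. Those two carbons are the α- and β-carbons of an enol ether in an enantiopure 4-isobutenyl-4H-pyrano[3,2-c]quinolinone, and the quinolone C3=C4–O–CMe2 unit of the other half is a latent cationic 2-oxadiene. In one operation the 2-(quinolon-4-yloxy)prop-2-yl cation, released from an isopropenyl ether, adds across that enol ether in a formal oxa-Povarov [4+2] reaction. This closes the ring and sets both ring-fusion stereocentres from the single centre installed earlier by an organocatalytic Michael addition.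

Key step: step 7

Remark on the chemistry: the target is read as cis-fused at the two ring-fusion CH groups, with the isobutenyl group trans to the CMe2 group. In the numbering of the isobutenyl-bearing pyranoquinolinone this is (2R,3S,4S). 4-Hydroxy-2-quinolones are drawn as the 4-hydroxy tautomers.

**Step 1**
Reactants: 1 2,3-dimethoxyaniline
Product: 3 2,3-dimethoxy-N-methylaniline, via N-(methoxymethyl)aniline 2 (not isolated)
Conditions: (CH2O)n, NaOMe, MeOH, reflux; then NaBH4, reflux
Reagents that add atoms: paraformaldehyde (as formaldehyde), C=O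
Why: Reductive mono-N-methylation (reductive amination): formaldehyde and the aniline condense in methanolic NaOMe to the N-(methoxymethyl)aniline, which NaBH4 reduces through the iminium ion, so that dialkylation should be avoided.

**Step 2**
Reactants: 3 2,3-dimethoxy-N-methylaniline; 4 Meldrum's acid (2,2-dimethyl-1,3-dioxane-4,6-dione)
Product: 6 4-hydroxy-7,8-dimethoxy-1-methylquinolin-2(1H)-one, via malonamic acid 5 (not isolated)
Conditions: toluene, 90 °C; concentrate; then Eaton's reagent (P2O5 in MeSO3H), 70 °C
Reagents that add atoms: none
Why: Aminolysis of Meldrum's acid with loss of acetone gives the N-aryl-N-methylmalonamic acid, and Eaton's reagent then effects intramolecular Friedel–Crafts acylation at the only free position ortho to nitrogen (para to the 3-methoxy group), the product enolising to the 4-hydroxy-2-quinolone.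

**Step 3**
Reactants: 7 3-methylbut-2-enal; 8 (triphenylphosphoranylidene)acetaldehyde
Product: 9 (2E)-5-methylhexa-2,4-dienal
Conditions: toluene, 80 °C
Reagents that add atoms: none
Why: Wittig reaction of the stabilised formylmethylene ylide with the enal should give the (E)-configured two-carbon-homologated dienal.

**Step 4**
Reactants: 6 4-hydroxy-7,8-dimethoxy-1-methylquinolin-2(1H)-one; 9 (2E)-5-methylhexa-2,4-dienal
Product: 11 (4R)-2-hydroxy-7,8-dimethoxy-6-methyl-4-(2-methylprop-1-en-1-yl)-2,3,4,6-tetrahydro-5H-pyrano[3,2-c]quinolin-5-one (both C2 epimers), via Michael adduct aldehyde 10 (not isolated)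
Conditions: (R)-α,α-diphenylprolinol trimethylsilyl ether (20 mol%), PhCO2H (20 mol%), CH2Cl2, 0 °C to rt
Reagents that add atoms: none
Why: Iminium-ion catalysis by the diarylprolinol silyl ether: C3 of the 4-hydroxyquinolone adds in a Michael reaction to the β-carbon of the s-trans (E)-iminium ion (the δ-carbon is blocked by its two methyl groups) on the face not shielded by the CPh2OSiMe3 group, which should set the (R) centre, and the released aldehyde is trapped by the 4-OH as the lactol.

**Step 5**
Reactants: 11 lactol (4R)
Product: 13 (4S)-7,8-dimethoxy-6-methyl-4-(2-methylprop-1-en-1-yl)-4,6-dihydro-5H-pyrano[3,2-c]quinolin-5-one, via anomeric mesylate 12 (not isolated)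
Conditions: MsCl, Et3N, CH2Cl2, 0 °C to rt
Reagents that add atoms: none
Why: Sulfonylation of the lactol OH gives an anomeric mesylate that ionises to the cyclic oxocarbenium ion and loses the C3 proton to Et3N (E1-type dehydration) to give the enol ether, the C4 stereocentre being untouched (its descriptor becomes S only because the CIP priorities change).

**Step 6**
Reactants: 6 4-hydroxy-7,8-dimethoxy-1-methylquinolin-2(1H)-one; 14 isopropenylboronic acid pinacol ester
Product: 15 7,8-dimethoxy-1-methyl-4-(prop-1-en-2-yloxy)quinolin-2(1H)-one
Conditions: Cu(OAc)2 (20 mol%), pyridine, 4 Å MS, O2 (1 atm), CH2Cl2, rt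
Reagents that add atoms: none
Why: Chan–Lam-type oxidative coupling: the alkenyl group is transferred from boron to divalent copper bound to the acidic enol oxygen, and C–O reductive elimination from trivalent copper, with O2 as terminal oxidant, should give the isopropenyl ether at oxygen rather than at C3.

**Step 7**
Reactants: 15 7,8-dimethoxy-1-methyl-4-(prop-1-en-2-yloxy)quinolin-2(1H)-one; 13 (4S)-4H-pyranoquinolinone enol ether
Product: 19 target CNP0314650.1, via α-chloro ether 16 (not isolated), via aryloxycarbenium triflate 17 (not isolated), via pyranyl oxocarbenium triflate 18 (not isolated)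
Conditions: 15, HCl (1.0 M in Et2O, 1 equiv to 15), CH2Cl2, −78 to −40 °C; then 13, 2,6-di-tert-butyl-4-methylpyridine, AgOSO2CF3, CH2Cl2, −78 to −30 °C; aq. NaHCO3
Reagents that add atoms: none
Why: Proposed new method: HCl converts all of 15 into the covalent α-chloro ether 16 (so no nucleophilic isopropenyl ether remains), AgOSO2CF3 abstracts chloride to give the 2-aryloxyprop-2-yl cation 17 (a cationic 2-oxadiene, quinolone C3=C4–O+=CMe2), the enol-ether β-carbon of 13 attacks its carbenium carbon to form the C–CMe2 bond, and the resulting cyclic oxocarbenium ion 18 is captured by the nucleophilic C3 of the tethered 4-alkoxy-2-quinolone with loss of a proton to the hindered pyridine, a stepwise formal inverse-electron-demand [4+2] cycloaddition. The closest known reaction type is the oxa-Povarov reaction of phenol-derived aryl oxocarbenium ions with alkenes to give chromans (together with Lewis-acid-promoted additions of α-chloro ethers to alkenes), which has not been shown for a ketone-derived 4-quinolonyloxy carbenium ion. The one ring closed is the gem-dimethyl dihydropyran ring, by a 6-(enolendo)-exo-trig Friedel–Crafts attack on the cyclic oxocarbenium ion. The C–CMe2 ring-fusion centre is set by approach of the cation anti to the pseudoaxial isobutenyl group on the adjacent stereocentre of 13 (1,2-induction), and the O,C-benzylic ring-fusion centre is set by the short O–CMe2 tether, which sits pseudoaxial (trans-diaxial to isobutenyl) and should reach the oxocarbenium carbon only from its own face, giving the cis ring fusion. The step needs regioselectivity (secured by the polarity of the enol ether: nucleophilic β-carbon, oxygen-stabilised α-cation), chemoselectivity for the enol ether over the isobutenyl alkene (the enol ether leads to the better stabilised cation) and suppression of proton-catalysed self-reaction of 13 (secured by the hindered pyridine as proton trap).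

**Compound list**

1 | 2,3-dimethoxyaniline | COc1cccc(N)c1OC | starting material
2 | 2,3-dimethoxy-N-(methoxymethyl)aniline | COCNc1cccc(OC)c1OC | intermediate (not isolated)
3 | 2,3-dimethoxy-N-methylaniline | CNc1cccc(OC)c1OC | intermediate
4 | Meldrum's acid | CC1(C)OC(=O)CC(=O)O1 | starting material
5 | 3-[(2,3-dimethoxyphenyl)(methyl)amino]-3-oxopropanoic acid | CN(C(=O)CC(=O)O)c1cccc(OC)c1OC | intermediate (not isolated)
6 | 4-hydroxy-7,8-dimethoxy-1-methylquinolin-2(1H)-one | COc1ccc2c(O)cc(=O)n(C)c2c1OC | intermediate
7 | 3-methylbut-2-enal | CC(C)=CC=O | starting material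
8 | (triphenylphosphoranylidene)acetaldehyde | O=CC=P(c1ccccc1)(c1ccccc1)c1ccccc1 | starting material
9 | (2E)-5-methylhexa-2,4-dienal | CC(C)=C/C=C/C=O | intermediate
10 | (3R)-3-(4-hydroxy-7,8-dimethoxy-1-methyl-2-oxo-1,2-dihydroquinolin-3-yl)-5-methylhex-4-enal | COc1ccc2c(O)c([C@@H](C=C(C)C)CC=O)c(=O)n(C)c2c1OC | intermediate (not isolated)
11 | (4R)-2-hydroxy-7,8-dimethoxy-6-methyl-4-(2-methylprop-1-en-1-yl)-2,3,4,6-tetrahydro-5H-pyrano[3,2-c]quinolin-5-one, C2 epimers | COc1ccc2c3c(c(=O)n(C)c2c1OC)[C@@H](C=C(C)C)CC(O)O3 | intermediate
12 | 2-O-methanesulfonate of 11 | COc1ccc2c3c(c(=O)n(C)c2c1OC)[C@@H](C=C(C)C)CC(OS(C)(=O)=O)O3 | intermediate (not isolated)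
13 | (4S)-7,8-dimethoxy-6-methyl-4-(2-methylprop-1-en-1-yl)-4,6-dihydro-5H-pyrano[3,2-c]quinolin-5-one | COc1ccc2c3c(c(=O)n(C)c2c1OC)[C@@H](C=C(C)C)C=CO3 | intermediate
14 | isopropenylboronic acid pinacol ester | CC(=C)B1OC(C)(C)C(C)(C)O1 | starting material
15 | 7,8-dimethoxy-1-methyl-4-(prop-1-en-2-yloxy)quinolin-2(1H)-one | COc1ccc2c(OC(C)=C)cc(=O)n(C)c2c1OC | intermediate
16 | 4-[(2-chloropropan-2-yl)oxy]-7,8-dimethoxy-1-methylquinolin-2(1H)-one | COc1ccc2c(OC(C)(C)Cl)cc(=O)n(C)c2c1OC | intermediate (not isolated)
17 | (7,8-dimethoxy-1-methyl-2-oxo-1,2-dihydroquinolin-4-yl)(propan-2-ylidene)oxonium triflate | COc1ccc2c([O+]=C(C)C)cc(=O)n(C)c2c1OC.[O-]S(=O)(=O)C(F)(F)F | intermediate (not isolated)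
18 | cyclic oxocarbenium triflate of the pyranoquinolinone carrying the 2-(quinolon-4-yloxy)propan-2-yl group at C3, trans to the C4 isobutenyl group | COc1ccc2c3c(c(=O)n(C)c2c1OC)[C@@H](C=C(C)C)[C@H](C(C)(C)Oc1cc(=O)n(C)c2c(OC)c(OC)ccc12)C=[O+]3.[O-]S(=O)(=O)C(F)(F)F | intermediate (not isolated)
19 | CNP0314650.1, cis-fused bis(pyranoquinolinone) dimer, (2R,3S,4S) in the numbering of the isobutenyl-bearing pyranoquinolinone | COc1ccc2c3c(c(=O)n(C)c2c1OC)[C@@H](C=C(C)C)[C@H]1[C@@H](O3)c2c(c3ccc(OC)c(OC)c3n(C)c2=O)OC1(C)C | target

**Step count and risks**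

Total steps: 7. Longest linear sequence: 5 steps (steps 1, 2, 4, 5, 7).

Steps most likely to fail:

1. Step 7 (proposed new method). The aryloxycarbenium ion may be intercepted by the isobutenyl alkene instead of the enol ether, may lose a proton back to the isopropenyl ether and then self-add, or may fragment at the vinylogous acyl carbon. The ring closure may also occur on the wrong face.

2. Step 4. The dienal may be consumed by 1,6-addition or by Knoevenagel condensation followed by oxa-6π electrocyclisation, and facial discrimination at the dienyl iminium ion may be poor. Fallback setting out from 6 and returning at 11: von Pechmann annulation of 6 with malic acid in concentrated H2SO4 should give the pyranoquinolinedione F1. Rhodium-catalysed asymmetric conjugate addition of 2-methylprop-1-enylboronic acid (Rh(acac)(C2H4)2, the Segphos enantiomer that delivers the (4R) product, dioxane/H2O, 60 °C) should give the (4R)-dihydropyranone F2. Reduction of its enol lactone with i-Bu2AlH (CH2Cl2, −78 °C) should give lactol 11.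

3. Step 6. Transmetalation and C–O coupling at the weakly nucleophilic, chelating vinylogous acid may be sluggish, with protodeboronation of the boronate or attack at C3 competing. Fallback setting out from 6 and returning at 15: acetylation (Ac2O, pyridine) should give the 4-acetate F3. Carbonyl methylenation of its ester with the Tebbe reagent Cp2Ti(μ-Cl)(μ-CH2)AlMe2 (THF, pyridine, −40 to 0 °C) should give the isopropenyl ether 15, the ester reacting ahead of the ring amide.

**Further compounds**

F1 | step 4 | 7,8-dimethoxy-6-methyl-2H-pyrano[3,2-c]quinoline-2,5(6H)-dione | COc1ccc2c3c(c(=O)n(C)c2c1OC)C=CC(=O)O3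
F2 | step 4 | (4R)-7,8-dimethoxy-6-methyl-4-(2-methylprop-1-en-1-yl)-3,4-dihydro-2H-pyrano[3,2-c]quinoline-2,5(6H)-dione | COc1ccc2c3c(c(=O)n(C)c2c1OC)[C@@H](C=C(C)C)CC(=O)O3
F3 | step 6 | 7,8-dimethoxy-1-methyl-2-oxo-1,2-dihydroquinolin-4-yl acetate | COc1ccc2c(OC(C)=O)cc(=O)n(C)c2c1OC
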